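**Retrosynthetic overview**

1. The strategy rests on one bond: C7, the lactone CH–O carbon that is allylic to the Z C5=C6 alkene, is bonded to C8, the butenolide β-carbon that also carries the C9 methylene. This bond belongs to both the ten-membered carbocycle (ring B) and the butenolide (ring C).
2. Last disconnection C7–C8: an alkenylchromium at C8 of a Z β-triflyloxy-α-methyl enoate adds to a C7 Z-enal, and the C7 alkoxide then lactonises on the cis methyl ester.
3. Seco precursor 29 comes from ring-A aldehyde 21 and methyl propanoate (aldol, oxidation, Z-triflation). The C11 methyl comes from an enol triflate by Stille coupling. The C2 propanoate and C14 acetate come from an Evans–Tishchenko reduction followed by acetylation.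
4. Ring-A stereocentres: C10 by Rh/(S)-BINAP vinyl addition to dienone 6; C1 and C2 by aldol of the α'-enolate with the nerol-derived aldehyde 5; C14 by 1,3-anti hydride delivery from C2.
5. Ring order: ring A (cyclohexene, from 6) first; ring B and then ring C in the last step.

Key step: step 19

Remark (locants): atoms carry the briarane locants of the target throughout. C1 is the quaternary methyl-bearing carbon, C2 the CH–O–propanoyl carbon, C5 (methyl-bearing)=C6, C7 the lactone CH–O, C8 the butenolide β-carbon, C9 the CH2, C10 the ring-fusion CH, C11 (methyl-bearing)=C12, C13 the CH2, C14 the CH–OAc, C17 the methyl-bearing butenolide α-carbon. The target is (1S,2S,5Z,7S,10S,14S).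

Remark (assumption): the Rh/(S)-BINAP alkenyl addition is taken to show with dienone 6 the facial preference known for cyclohex-2-enone; if the sense were opposite, (R)-BINAP would be used.

**Route**

Step 1
Reactants: 1 nerol
Product: 2 neryl tert-butyldimethylsilyl ether
Conditions: TBSCl, imidazole, DMF, 0 → 25 °C
Reagents that add atoms: tert-butyldimethylsilyl chloride, CC(C)(C)[Si](C)(C)Cl
Why: Imidazole-promoted silylation of the primary allylic alcohol should proceed cleanly and leaves the Z alkene untouched.

Step 2
Reactants: 2 neryl tert-butyldimethylsilyl ether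
Product: 3 6,7-epoxyneryl tert-butyldimethylsilyl ether (racemic epoxide)
Conditions: mCPBA (1.0 equiv), NaHCO3, CH2Cl2, −20 → 0 °C
Reagents that add atoms: 3-chloroperbenzoic acid, OOC(=O)c1cccc(Cl)c1
Why: Prilezhaev epoxidation should select the more electron-rich distal alkene because the proximal one is deactivated by the allylic silyloxy group; the racemic epoxide stereocentre is destroyed in step 3.

Step 3
Reactants: 3 6,7-epoxyneryl tert-butyldimethylsilyl ether
Product: 5 (4Z)-6-[(tert-butyldimethylsilyl)oxy]-4-methylhex-4-enal, via diol 4 (not isolated)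
Conditions: H5IO6, THF/Et2O, 0 °C
Reagents that add atoms: none
Why: Periodic acid should open the trisubstituted epoxide to the 1,2-diol and cleave it in the same flask (Malaprade glycol cleavage), giving the C2–C7 aldehyde with the Z C5=C6 alkene intact.

Step 4
Reactants: 6 4,4-dimethoxycyclohexa-2,5-dien-1-one; 7 potassium vinyltrifluoroborate
Product: 8 (5S)-5-ethenyl-4,4-dimethoxycyclohex-2-en-1-one
Conditions: [Rh(cod)2]BF4 (3 mol%), (S)-BINAP, 7 (1.2 equiv), Et3N, toluene/H2O, 30 °C
Reagents that add atoms: none
Why: Hayashi–Miyaura rhodium-catalysed asymmetric 1,4-addition desymmetrises the prochiral quinone monoketal, and the (S)-BINAP-bound alkenylrhodium should select the enone face that sets C10 as drawn.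

Step 5
Reactants: 8 (5S)-5-ethenyl-4,4-dimethoxycyclohex-2-en-1-one
Product: 10 (5R,6R)-5-ethenyl-4,4-dimethoxy-6-methylcyclohex-2-en-1-one, via lithium dienolate 9 (not isolated)
Conditions: LiN(i-Pr)2, THF, −78 °C; MeI, −78 → −30 °C
Reagents that add atoms: iodomethane, CI
Why: Kinetic α'-deprotonation (the γ-position is the quaternary ketal carbon) and SN2 methylation of the cross-conjugated enolate should place the methyl anti to the vinyl group; this C1 centre is planarised again in step 6, so its ratio does not matter.

Step 6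
Reactants: 10 (5R,6R)-5-ethenyl-4,4-dimethoxy-6-methylcyclohex-2-en-1-one; 5 (4Z)-6-[(tert-butyldimethylsilyl)oxy]-4-methylhex-4-enal
Product: 12 aldol adduct (5R,6S)-5-ethenyl-6-[(1S,4Z)-6-[(tert-butyldimethylsilyl)oxy]-1-hydroxy-4-methylhex-4-en-1-yl]-4,4-dimethoxy-6-methylcyclohex-2-en-1-one, via lithium enolate 11 (not isolated)
Conditions: LiN(i-Pr)2, THF, −78 → −40 °C; then 5, −78 °C; aq. NH4Cl at −78 °C
Reagents that add atoms: none
Why: Directed aldol addition of the tetrasubstituted lithium α'-enolate creates quaternary C1 and the C2 carbinol: the aldehyde should approach anti to the C10 vinyl group (chain trans to vinyl, methyl cis), and the Zimmerman–Traxler chair with the aldehyde chain equatorial and the C1 methyl cis to the enolate oxygen should give 2S.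

Step 7
Reactants: 12 aldol adduct
Product: 13 (1S,4Z)-6-[(tert-butyldimethylsilyl)oxy]-1-[(1R,2R,6S)-2-ethenyl-6-hydroxy-3,3-dimethoxy-1-methylcyclohex-4-en-1-yl]-4-methylhex-4-en-1-yl propanoate
Conditions: propanal (6 equiv), SmI2 (0.3 equiv), THF, −10 °C
Reagents that add atoms: propanal, CCC=O
Why: Evans–Tishchenko reduction: the C2 hydroxyl adds to propanal and the samarium-bound hemiacetal delivers hydride intramolecularly to the C14 carbonyl through a chair-like transition state, which should give the 1,3-anti C14 alcohol (14S) and leave the C2 oxygen as the propanoate the target needs.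

Step 8
Reactants: 13 C2 propanoate C14 alcohol
Product: 14 (1S,4Z)-1-[(1S,2R,6S)-6-acetoxy-2-ethenyl-3,3-dimethoxy-1-methylcyclohex-4-en-1-yl]-6-[(tert-butyldimethylsilyl)oxy]-4-methylhex-4-en-1-yl propanoate
Conditions: Ac2O, DMAP, pyridine, CH2Cl2, 0 → 25 °C
Reagents that add atoms: acetic anhydride, CC(=O)OC(C)=O
Why: DMAP-catalysed acetylation of the only free hydroxyl (nucleophilic acyl substitution) touches no stereocentre.

Step 9
Reactants: 14 C14 acetate dimethyl ketal
Product: 15 C11 enone (ketal of 14 replaced by C=O; all stereocentres as in 14)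
Conditions: PPTS (cat.), acetone/H2O, 25 °C
Reagents that add atoms: water, O
Why: Mild acid hydrolysis of the allylic dimethyl ketal, far more labile than the silyl ether and the two esters, should unveil the C11 ketone as a cyclohexenone.

Step 10
Reactants: 15 C11 enone
Product: 17 ring-A enol triflate (C11 triflate; C11=C12), via lithium enolate 16 (not isolated)
Conditions: LiBH(s-Bu)3 (1.1 equiv), THF, −78 °C; then PhNTf2, −78 → 0 °C
Reagents that add atoms: N-phenylbis(trifluoromethanesulfonimide), O=S(=O)(N(c1ccccc1)S(=O)(=O)C(F)(F)F)C(F)(F)F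
Why: Conjugate hydride reduction of the β-unsubstituted cyclohexenone by the hindered borohydride generates the C11–C12 enolate regiospecifically and O-triflation traps it (Crisp–Scott protocol), so the triflate sits at C11=C12 and C10 is never enolised.

Step 11
Reactants: 17 ring-A enol triflate
Product: 18 (1S,4Z)-1-[(1S,2S,6S)-6-acetoxy-2-ethenyl-1,3-dimethylcyclohex-3-en-1-yl]-6-[(tert-butyldimethylsilyl)oxy]-4-methylhex-4-en-1-yl propanoate
Conditions: Me4Sn, Pd(PPh3)4 (5 mol%), LiCl, THF, 65 °C
Reagents that add atoms: tetramethylstannane, C[Sn](C)(C)C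
Why: Stille cross-coupling of the alkenyl triflate (zerovalent palladium, LiCl) should install the C11 methyl with the C11=C12 alkene in place, and the esters, silyl ether and other alkenes are inert.

Step 12
Reactants: 18 C10 vinyl compound
Product: 20 primary alcohol (C8 hydroxyl; 1S,2S,10S,14S), via B-alkyl-9-BBN 19 (not isolated)
Conditions: 9-BBN, THF, 0 → 25 °C; then NaBO3·4H2O, THF/H2O, 25 °C
Reagents that add atoms: sodium perborate, [Na+].[O-]OB=O
Why: Anti-Markovnikov hydroboration with the bulky borane 9-BBN should select the monosubstituted vinyl group over the two trisubstituted alkenes, and perborate oxidation spares the esters.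

Step 13
Reactants: 20 primary alcohol
Product: 21 ring-A aldehyde (C8 aldehyde; 1S,2S,10S,14S)
Conditions: Dess–Martin periodinane, NaHCO3, CH2Cl2, 0 → 25 °C
Reagents that add atoms: none
Why: Buffered Dess–Martin oxidation of a primary alcohol to the aldehyde is mild and non-epimerising.

Step 14
Reactants: 21 ring-A aldehyde; 22 methyl propanoate
Product: 24 β-hydroxy ester (C8 carbinol; mixture at C8 and C17), via lithium enolate 23 (not isolated)
Conditions: 22, LiN(i-Pr)2, THF, −78 °C; then 21, −78 °C; aq. NH4Cl
Reagents that add atoms: none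
Why: Aldol addition of the preformed lithium ester enolate to the aldehyde at −78 °C, much faster than attack on the acetate or propanoate, forms C8–C17; the two new stereocentres are removed in steps 15 and 16.

Step 15
Reactants: 24 β-hydroxy ester
Product: 25 α-methyl β-keto ester (C8 ketone)
Conditions: Dess–Martin periodinane, NaHCO3, CH2Cl2, 25 °C
Reagents that add atoms: none
Why: Dess–Martin oxidation of the β-hydroxy ester should give the β-keto ester without touching the other functions.

Step 16
Reactants: 25 α-methyl β-keto ester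
Product: 27 Z enol triflate (C8 triflate cis to the ester; C7 silyl ether), via sodium enolate 26 (not isolated)
Conditions: NaH (1.05 equiv), Et2O, 0 °C; then Tf2O, 0 °C
Reagents that add atoms: trifluoromethanesulfonic anhydride, O=S(=O)(OS(=O)(=O)C(F)(F)F)C(F)(F)F
Why: O-Triflation of the sodium-chelated enolate of the β-keto ester, the only site deprotonated by one equivalent of base, should give the Z isomer because the cation holds the ketone and ester oxygens syn.

Step 17
Reactants: 27 Z enol triflate silyl ether
Product: 28 C7 allylic alcohol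
Conditions: HF·pyridine, pyridine, THF, 0 °C
Reagents that add atoms: none
Why: Buffered fluoride desilylation should free the primary allylic alcohol and leave the enol triflate and the three esters intact.

Step 18
Reactants: 28 C7 allylic alcohol
Product: 29 seco enal–enol triflate (Z enal at C7; Z enol triflate at C8)
Conditions: Dess–Martin periodinane, NaHCO3, CH2Cl2, 0 °C
Reagents that add atoms: none
Why: Buffered Dess–Martin oxidation of the allylic alcohol should give the Z enal without Z-to-E isomerisation.

Step 19
Reactants: 29 seco enal–enol triflate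
Product: 32 target lactone CNP0112230.2, via alkenylchromium 30 (not isolated), via chromium alkoxide 31 (not isolated)
Conditions: CrCl2 (10 equiv), NiCl2 (1 mol% of Cr), degassed DMSO, 25 °C, slow addition of 29 to about 2 mM
Reagents that add atoms: none
Why: Zerovalent nickel, formed from NiCl2 by CrCl2, inserts into the C8–O bond of the electron-poor enol triflate and passes the alkenyl group to trivalent chromium, and alkenylchromium 30 adds 1,2 to the C7 aldehyde (Nozaki–Hiyama–Kishi reaction). The closest known reactions are NiCl2/CrCl2 couplings of Z β-halo- and β-triflyloxy-enoates with aldehydes that give butenolides directly, and chromium-mediated closures of medium carbocycles. Ring B closes by a 10-exo-trig carbonyl addition that forms C7–C8, and ring C closes by a 5-exo-trig acyl substitution of chromium alkoxide 31 on the methyl ester held cis to it across C8=C17. C7 is the only new stereocentre and is under substrate control: the Z C5=C6 alkene, the trans C1/C10 junction and the C2 ester shape the closing chain, and the 7S face is the one expected but is not secured by any reagent. The step needs chemoselectivity (the organochromium should ignore the acetate, propanoate and enoate), retention of the Z triflate geometry (so that addition and lactonisation are one operation) and closure over dimerisation, which high dilution is meant to secure.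

**Compound list**

1 | nerol, (2Z)-3,7-dimethylocta-2,6-dien-1-ol | CC(C)=CCC/C(C)=C\CO | starting material
2 | neryl tert-butyldimethylsilyl ether | CC(C)=CCC/C(C)=C\CO[Si](C)(C)C(C)(C)C | intermediate
3 | 6,7-epoxyneryl tert-butyldimethylsilyl ether (racemic epoxide) | CC1(C)OC1CC/C(C)=C\CO[Si](C)(C)C(C)(C)C | intermediate
4 | 6,7-diol from 3 (racemic; not isolated) | CC(C)(O)C(O)CC/C(C)=C\CO[Si](C)(C)C(C)(C)C | intermediate
5 | (4Z)-6-[(tert-butyldimethylsilyl)oxy]-4-methylhex-4-enal (C2–C7) | O=CCC/C(C)=C\CO[Si](C)(C)C(C)(C)C | intermediate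
6 | 4,4-dimethoxycyclohexa-2,5-dien-1-one | COC1(OC)C=CC(=O)C=C1 | starting material
7 | potassium vinyltrifluoroborate | [K+].C=C[B-](F)(F)F | starting material
8 | (5S)-5-ethenyl-4,4-dimethoxycyclohex-2-en-1-one | C=C[C@H]1C(OC)(OC)C=CC(=O)C1 | intermediate
9 | lithium dienolate of 8 (not isolated) | C=C[C@H]1C(OC)(OC)C=CC(O[Li])=C1 | intermediate
10 | (5R,6R)-5-ethenyl-4,4-dimethoxy-6-methylcyclohex-2-en-1-one (methyl trans to vinyl) | C=C[C@H]1C(OC)(OC)C=CC(=O)[C@@H]1C | intermediate
11 | lithium enolate of 10 (not isolated) | C=C[C@H]1C(OC)(OC)C=CC(O[Li])=C1C | intermediate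
12 | aldol adduct, (5R,6S)-5-ethenyl-6-[(1S,4Z)-6-[(tert-butyldimethylsilyl)oxy]-1-hydroxy-4-methylhex-4-en-1-yl]-4,4-dimethoxy-6-methylcyclohex-2-en-1-one | C=C[C@H]1C(OC)(OC)C=CC(=O)[C@]1(C)[C@H](CC/C(C)=C\CO[Si](C)(C)C(C)(C)C)O | intermediate
13 | (1S,4Z)-6-[(tert-butyldimethylsilyl)oxy]-1-[(1R,2R,6S)-2-ethenyl-6-hydroxy-3,3-dimethoxy-1-methylcyclohex-4-en-1-yl]-4-methylhex-4-en-1-yl propanoate | C=C[C@H]1C(OC)(OC)C=C[C@H](O)[C@]1(C)[C@H](CC/C(C)=C\CO[Si](C)(C)C(C)(C)C)OC(=O)CC | intermediate
14 | (1S,4Z)-1-[(1S,2R,6S)-6-acetoxy-2-ethenyl-3,3-dimethoxy-1-methylcyclohex-4-en-1-yl]-6-[(tert-butyldimethylsilyl)oxy]-4-methylhex-4-en-1-yl propanoate | C=C[C@H]1C(OC)(OC)C=C[C@H](OC(C)=O)[C@]1(C)[C@H](CC/C(C)=C\CO[Si](C)(C)C(C)(C)C)OC(=O)CC | intermediate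
15 | C11 enone: 14 with the ketal replaced by C=O (C12=C13 enone; stereocentres as in 14) | C=C[C@H]1C(=O)C=C[C@H](OC(C)=O)[C@]1(C)[C@H](CC/C(C)=C\CO[Si](C)(C)C(C)(C)C)OC(=O)CC | intermediate
16 | lithium C11–C12 enolate from 1,4-reduction of 15 (not isolated) | C=C[C@H]1C(O[Li])=CC[C@H](OC(C)=O)[C@]1(C)[C@H](CC/C(C)=C\CO[Si](C)(C)C(C)(C)C)OC(=O)CC | intermediate
17 | ring-A enol triflate: C11 triflate on C11=C12, with C10 vinyl, C14 acetate, C2 propanoate, C7 silyl ether | C=C[C@H]1C(OS(=O)(=O)C(F)(F)F)=CC[C@H](OC(C)=O)[C@]1(C)[C@H](CC/C(C)=C\CO[Si](C)(C)C(C)(C)C)OC(=O)CC | intermediate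
18 | (1S,4Z)-1-[(1S,2S,6S)-6-acetoxy-2-ethenyl-1,3-dimethylcyclohex-3-en-1-yl]-6-[(tert-butyldimethylsilyl)oxy]-4-methylhex-4-en-1-yl propanoate | C=C[C@H]1C(C)=CC[C@H](OC(C)=O)[C@]1(C)[C@H](CC/C(C)=C\CO[Si](C)(C)C(C)(C)C)OC(=O)CC | intermediate
19 | B-alkyl-9-BBN adduct of 18 at C8 (not isolated) | B1(C2CCCC1CCC2)CC[C@H]1C(C)=CC[C@H](OC(C)=O)[C@]1(C)[C@H](CC/C(C)=C\CO[Si](C)(C)C(C)(C)C)OC(=O)CC | intermediate
20 | primary alcohol: 18 with C10 2-hydroxyethyl in place of vinyl (1S,2S,10S,14S) | OCC[C@H]1C(C)=CC[C@H](OC(C)=O)[C@]1(C)[C@H](CC/C(C)=C\CO[Si](C)(C)C(C)(C)C)OC(=O)CC | intermediate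
21 | ring-A aldehyde: C10 2-oxoethyl (C8 aldehyde; 1S,2S,10S,14S) | O=CC[C@H]1C(C)=CC[C@H](OC(C)=O)[C@]1(C)[C@H](CC/C(C)=C\CO[Si](C)(C)C(C)(C)C)OC(=O)CC | intermediate
22 | methyl propanoate | CCC(=O)OC | starting material
23 | lithium enolate of methyl propanoate (not isolated) | CC=C(OC)O[Li] | intermediate
24 | β-hydroxy ester: methyl 3-hydroxy-2-methylbutanoate carrying ring A at C4 (C8 and C17 epimers; 1S,2S,10S,14S) | COC(=O)C(C)C(O)C[C@H]1C(C)=CC[C@H](OC(C)=O)[C@]1(C)[C@H](CC/C(C)=C\CO[Si](C)(C)C(C)(C)C)OC(=O)CC | intermediate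
25 | α-methyl β-keto ester (C8 ketone; C17 epimers) | COC(=O)C(C)C(=O)C[C@H]1C(C)=CC[C@H](OC(C)=O)[C@]1(C)[C@H](CC/C(C)=C\CO[Si](C)(C)C(C)(C)C)OC(=O)CC | intermediate
26 | sodium enolate of 25 (chelated; not isolated) | COC(=O)/C(C)=C(O[Na])/C[C@H]1C(C)=CC[C@H](OC(C)=O)[C@]1(C)[C@H](CC/C(C)=C\CO[Si](C)(C)C(C)(C)C)OC(=O)CC | intermediate
27 | Z enol triflate, C7 silyl ether: methyl (2Z)-2-methyl-3-(triflyloxy)but-2-enoate carrying ring A at C4 | COC(=O)/C(C)=C(OS(=O)(=O)C(F)(F)F)/C[C@H]1C(C)=CC[C@H](OC(C)=O)[C@]1(C)[C@H](CC/C(C)=C\CO[Si](C)(C)C(C)(C)C)OC(=O)CC | intermediate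
28 | Z enol triflate, C7 allylic alcohol | COC(=O)/C(C)=C(OS(=O)(=O)C(F)(F)F)/C[C@H]1C(C)=CC[C@H](OC(C)=O)[C@]1(C)[C@H](CC/C(C)=C\CO)OC(=O)CC | intermediate
29 | seco enal–enol triflate (Z enal at C7; Z β-triflyloxy-α-methyl enoate at C8; 1S,2S,10S,14S) | COC(=O)/C(C)=C(OS(=O)(=O)C(F)(F)F)/C[C@H]1C(C)=CC[C@H](OC(C)=O)[C@]1(C)[C@H](CC/C(C)=C\C=O)OC(=O)CC | intermediate
30 | C8 alkenylchromium dichloride from 29 (trivalent chromium; not isolated) | COC(=O)/C(C)=C([Cr](Cl)Cl)/C[C@H]1C(C)=CC[C@H](OC(C)=O)[C@]1(C)[C@H](CC/C(C)=C\C=O)OC(=O)CC | intermediate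
31 | ten-membered C7 chromium alkoxide with the ester cis across C8=C17 (not isolated) | CCC(=O)O[C@H]1CC/C(C)=C\[C@H](O[Cr](Cl)Cl)/C(=C(/C)C(=O)OC)C[C@H]2C(C)=CC[C@H](OC(C)=O)[C@]12C | intermediate
32 | target CNP0112230.2, (1S,2S,5Z,7S,10S,14S) tricyclic briarane butenolide with C2 propanoate and C14 acetate | CCC(=O)O[C@H]1CC/C(C)=C\[C@@H]2OC(=O)C(C)=C2C[C@H]2C(C)=CC[C@H](OC(C)=O)[C@]12C | target

**Totals and risks**

Total steps: 19. Longest linear sequence: 17 steps (nerol 1 to 32 through steps 1–3 and 6–19); 16 steps from dienone 6.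

Steps most likely to fail:

Step 19. The chromium-mediated closure may add to the wrong face of the enal, because nothing but the conformation of the closing ten-membered chain controls C7, and strain may slow the closure enough for protodemetallation to compete. The fallback sets out from 29 and accepts the closure with whatever C7 ratio it gives. If the 7R lactone 7-epi-32 F1 predominates, it would be converted with TBSOTf and Et3N in CH2Cl2 into the ring-fused 2-silyloxyfuran F2, which erases C7. Acid-mediated γ-protonation (HCl, THF/H2O, −78 → 0 °C) would then restore the conjugated butenolide and set C7 again by proton delivery rather than by carbon–carbon bond formation. The fallback comes back to the route at 32.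

Step 6. The tetrasubstituted enolate may add with eroded simple diastereoselection at C2, through a competing chair with the aldehyde chain axial, and the hindered aldolate may revert by retro-aldol. The fallback sets out from 12 obtained as a mixture of C2 epimers. Dess–Martin oxidation would give the non-enolisable β-diketone F3. Reduction with Zn(BH4)2 in Et2O at −20 °C should then take the saturated side-chain carbonyl in preference to the conjugated ring carbonyl and deliver hydride on the zinc chelate anti to the pseudoaxial C1 methyl, which gives the 2S carbinol. The fallback comes back to the route at 12.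

Step 10. The borohydride may reduce the C11 carbonyl 1,2 or attack the esters instead of adding 1,4, and proton transfer within the enolate before O-triflation would scramble the triflate position. The fallback sets out from 15. Conjugate reduction with [(Ph3P)CuH]6 in benzene with aqueous work-up would give the saturated C11 ketone F4. Kinetic deprotonation with KN(SiMe3)2 at the less hindered C12 methylene at −78 °C and trapping with PhNTf2 would then give the same enol triflate. The fallback comes back to the route at 17.

Further compounds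
F1 | step 19 | 7-epi-32, the 7R lactone | CCC(=O)O[C@H]1CC/C(C)=C\[C@H]2OC(=O)C(C)=C2C[C@H]2C(C)=CC[C@H](OC(C)=O)[C@]12C
F2 | step 19 | ring-fused 2-[(tert-butyldimethylsilyl)oxy]-3-methylfuran from F1 | CCC(=O)O[C@H]1CC/C(C)=C\c2oc(O[Si](C)(C)C(C)(C)C)c(C)c2C[C@H]2C(C)=CC[C@H](OC(C)=O)[C@]12C
F3 | step 6 | β-diketone from 12 (C2 ketone) | C=C[C@H]1C(OC)(OC)C=CC(=O)[C@]1(C)C(=O)CC/C(C)=C\CO[Si](C)(C)C(C)(C)C
F4 | step 10 | saturated C11 ketone from 15 | C=C[C@H]1C(=O)CC[C@H](OC(C)=O)[C@]1(C)[C@H](CC/C(C)=C\CO[Si](C)(C)C(C)(C)C)OC(=O)CC
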